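**Plan**

- Retrosynthetic cuts: the C1–O acyl bond; the C8 carbonyl and C12 aldehyde oxygens (back to CH2 and CH3); then the C9–C11 bond is re-formed and the C1 oxygen is tied to C10 as an epoxide, which turns ring B plus its isopropenyl group into a pinane. Ring A is cut at C1=C10 (metathesis), C5–CH3, C3–C4 and C4=C5, back to nopinone.
- Enabling feature: in ring B (C5–C6–C7–C8–C9–C10) the C9=C10 alkene carries an allylic C1–O on one side and, 1,3 to C9, a C7 substituent (C11) at the isopropenyl oxidation pattern. This is the footprint left when a pin-2(10)-ene oxide breaks its C10–O and C9–C11 bonds.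
- Forward order: ring B arrives masked as the six-membered ring of (+)-β-pinene; ring A is built on it (aldol condensation, conjugate addition/methylation, methylenation, ring-closing metathesis); epoxidation and fragmentation open the four-membered ring to the octalin; esterification, C8 oxidation, C12 oxidation and ester cleavage finish.
- Stereochemistry: C7 is the pinene bridgehead. C4, C5 and C1 are each set by attack anti to the gem-dimethyl bridge (conjugate addition, enolate methylation, epoxidation). C4′ comes from (R)-3-bromo-2-methylpropan-1-ol.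
- Side chain: Cu-catalysed C5′–C6′ coupling, then oxidation/Wittig olefination and saponification.

Key step: step 7

Remark 1: positions are labelled C1–C15 as in eremophilanes (C4 bears CO2H, C5 the methyl, C7 the C11 unit, C8 the ketone, C9=C10 the ring alkene, C1 the acyloxy group); primed labels refer to the side chain.
Remark 2: the target's C7 configuration maps onto the (1R,5R)-pinane series, so (+)-β-pinene is assumed as a purchasable material (dearer than its enantiomer; also reachable from bulk (+)-α-pinene by the known contra-thermodynamic isomerisation). tert-Butyl glyoxylate is assumed purchasable and used freshly distilled.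

**Route**

Step 1
Reactants: 1 (+)-β-pinene [(1R,5R)-6,6-dimethyl-2-methylidenebicyclo[3.1.1]heptane]
Product: 3 (−)-nopinone [(1S,5R)-6,6-dimethylbicyclo[3.1.1]heptan-2-one], via ozonide 2 (not isolated)
Conditions: O3, CH2Cl2, −78 °C; Me2S, −78 °C → rt
Reagents that add atoms: ozone, [O-][O+]=O
Why: Ozonolysis (Criegee mechanism) of the exocyclic 1,1-disubstituted alkene with reductive work-up removes only the methylene carbon and leaves both bridgehead stereocentres untouched.

Step 2
Reactants: 3 (−)-nopinone; 4 tert-butyl glyoxylate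
Product: 7 tert-butyl (2E)-2-[(1S,5S)-6,6-dimethyl-2-oxobicyclo[3.1.1]heptan-3-ylidene]acetate, via lithium aldolate 5 (not isolated), via mesylate 6 (not isolated)
Conditions: LDA, THF, −78 °C; 4, −78 °C; MsCl, −78 → 0 °C; Et3N, 0 °C → rt
Reagents that add atoms: none
Why: Directed aldol addition of the only possible (C3) lithium enolate of 3 to the non-enolisable glyoxylate, then mesylation and E1cB elimination, should give the doubly activated exocyclic alkene in its thermodynamic E form (ester anti to the ring carbonyl), the geometry that step 3 translates into C4.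

Step 3
Reactants: 7 the E-alkylidene keto ester; 8 but-3-enylmagnesium bromide
Product: 10 tert-butyl (2S)-2-[(1S,3R,5S)-3,6,6-trimethyl-2-oxobicyclo[3.1.1]heptan-3-yl]hex-5-enoate, via magnesium enolate 9 (not isolated)
Conditions: 8 (1.5 equiv), CuBr·SMe2 (10 mol%), THF, −78 → −40 °C; MeI (5 equiv), DMPU, −40 °C → rt
Reagents that add atoms: iodomethane, CI
Why: In this tandem copper-catalysed conjugate addition–enolate alkylation the butenyl group should add β to the ketone (C4) on the face of the s-cis E-alkylidene ketone anti to the gem-dimethyl bridge (C4 = S), and the regiospecific enolate should be C-methylated again anti to the bridge, so that the methyl ends anti and the C4 branch syn (C5 = R), as in pinane enolate alkylations generally.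

Step 4
Reactants: 10 the methylated keto ester
Product: 11 tert-butyl (2S)-2-[(1S,3R,5S)-3,6,6-trimethyl-2-methylidenebicyclo[3.1.1]heptan-3-yl]hex-5-enoate
Conditions: Tebbe reagent, pyridine (cat.), THF/toluene, −40 → 0 °C; aq. NaOH
Reagents that add atoms: Tebbe reagent (written as its components), C=[Ti](C1C=CC=C1)C1C=CC=C1.C[Al](C)Cl
Why: Tebbe methylenation is non-basic (no epimerisation at the ester α-carbon C4), reaches ketones flanked by a quaternary centre and should leave the tert-butyl ester untouched at low temperature.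

Step 5
Reactants: 11 the diene ester
Product: 12 tert-butyl (1S,5S,7S,8aR)-8a,9,9-trimethyl-1,2,3,5,6,7,8,8a-octahydro-5,7-methanonaphthalene-1-carboxylate (ring A cyclohexene fused to the pinane; alkene C1=C10)
Conditions: Grubbs second-generation catalyst (5 mol%), CH2Cl2, 40 °C
Reagents that add atoms: none
Why: Ring-closing metathesis should initiate at the monosubstituted alkene and close six-membered ring A onto the 1,1-disubstituted alkene to the trisubstituted C1=C10 alkene, in which the C4 ester sits on the side of ring A away from the bridge, the configuration already delivered by step 3.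

Step 6
Reactants: 12 the tricyclic alkene
Product: 13 tert-butyl (1S,4R,4aS,5S,7S,8aR)-4,4a-epoxy-8a,9,9-trimethyldecahydro-5,7-methanonaphthalene-1-carboxylate (C1–C10 epoxide; oxygen anti to the gem-dimethyl bridge and cis to the C5 methyl)
Conditions: dimethyldioxirane, acetone, 0 °C
Reagents that add atoms: dimethyldioxirane, CC1(C)OO1
Why: Epoxidation with the neutral dioxirane (no acid, so the acid-labile pinane epoxide survives) should occur on the alkene face anti to the gem-dimethyl bridge, as for β-pinene itself, which places oxygen cis to the C5 methyl and sets C1 (R).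

Step 7
Reactants: 13 the epoxide
Product: 14 tert-butyl (1S,4R,7S,8aR)-4-hydroxy-8a-methyl-7-(prop-1-en-2-yl)-1,2,3,4,6,7,8,8a-octahydronaphthalene-1-carboxylate
Conditions: Cp2TiCl2 (2.5 equiv), Zn, THF, rt (preformed Cp2TiCl), slow addition of 13; cold 1 M HCl
Reagents that add atoms: none
Why: Titanocene(III) should transfer one electron to the epoxide and cleave the C10–O bond (tertiary radical at C10; oxygen and its configuration stay on C1), this cyclobutylcarbinyl radical should undergo β-scission of the strained C9–C11 bond to give the C9=C10 alkene and a tertiary C11 radical, and a second titanocene(III) should turn that radical into the isopropenyl group by removing a methyl hydrogen (mixed disproportionation/β-hydride elimination). The closest known reaction types are the Nugent–RajanBabu titanocene(III) epoxide opening with terminal dehydrogenation to exo-methylene allylic alcohols, the ring opening of C2-centred pinanyl radicals known from radical additions to β-pinene, and the heterolytic counterpart, the acid isomerisation of β-pinene oxide to perillyl alcohol. No ring is closed: the four-membered ring is opened and the pinane six-membered ring emerges as ring B of the octalin. No stereocentre is created: C1 (C–O bond untouched), C4, C5 and C7 (its bond to C11 persists) are carried over, and the position of the ring alkene is dictated by which σ-bond breaks. The step needs C10–O rather than C1–O homolysis (tertiary versus secondary radical), C9–C11 rather than C9–C8 scission (tertiary versus primary radical) and alkene-forming rather than reductive termination. The substrate secures the first two, and because C5 is quaternary and C9 a bridgehead the C10 radical has no β-hydrogen to lose, so ring opening is its only fast exit, while excess titanocene(III) favours the third.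

Step 8
Reactants: 15 (R)-3-bromo-2-methylpropan-1-ol; 16 propylmagnesium bromide
Product: 17 (S)-2-methylhexan-1-ol
Conditions: 16 (3 equiv), Li2CuCl4 (5 mol%), THF, −30 → 0 °C; 1 M HCl
Reagents that add atoms: none
Why: In this copper-catalysed sp3–sp3 cross-coupling (Kochi type) the first equivalent of Grignard reagent only deprotonates the hydroxyl group and the stereocentre is not involved, so it is carried over from the chiral pool (R becomes S only through the change in CIP priorities).

Step 9
Reactants: 17 (S)-2-methylhexan-1-ol; 18 ethyl 2-(triphenylphosphoranylidene)propanoate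
Product: 20 ethyl (2E,4S)-2,4-dimethyloct-2-enoate, via (S)-2-methylhexanal 19 (not isolated)
Conditions: TEMPO (10 mol%), PhI(OAc)2, CH2Cl2, rt; 18, rt → 40 °C
Reagents that add atoms: none
Why: The oxoammonium oxidation should give the aldehyde without epimerisation and the stabilised α-methyl ylide should trap it in the same flask (Wittig olefination) with the usual E selectivity, so that the configurationally labile α-branched aldehyde is never isolated.

Step 10
Reactants: 20 the ethyl ester
Product: 21 (2E,4S)-2,4-dimethyloct-2-enoic acid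
Conditions: LiOH, THF/MeOH/H2O, 45 °C; 1 M HCl
Reagents that add atoms: lithium hydroxide, [Li+].[OH-]
Why: Saponification of the ethyl ester should leave the γ-stereocentre alone, as it is not acidic under these conditions.

Step 11
Reactants: 14 the allylic alcohol; 21 the side-chain acid
Product: 23 tert-butyl (1S,4R,7S,8aR)-4-{[(2E,4S)-2,4-dimethyloct-2-enoyl]oxy}-8a-methyl-7-(prop-1-en-2-yl)-1,2,3,4,6,7,8,8a-octahydronaphthalene-1-carboxylate, via mixed anhydride 22 (not isolated)
Conditions: 21, 2,4,6-trichlorobenzoyl chloride, Et3N, THF, rt; 14, DMAP, toluene, rt → 40 °C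
Reagents that add atoms: none
Why: Yamaguchi esterification through the mixed anhydride should acylate the hindered secondary allylic alcohol with retention at C1 and without touching the tert-butyl ester.

Step 12
Reactants: 23 the diester
Product: 24 tert-butyl (1S,4R,7S,8aR)-4-{[(2E,4S)-2,4-dimethyloct-2-enoyl]oxy}-8a-methyl-6-oxo-7-(prop-1-en-2-yl)-1,2,3,4,6,7,8,8a-octahydronaphthalene-1-carboxylate
Conditions: CrO3, 3,5-dimethylpyrazole, CH2Cl2, −20 °C
Reagents that add atoms: chromium trioxide, O=[Cr](=O)=O
Why: Chromium(VI)–dimethylpyrazole allylic oxidation should convert the ring methylene C8 next to the trisubstituted C9=C10 alkene into the enone carbonyl, the selectivity by which valencene gives nootkatone with its isopropenyl group intact, while the other allylic position, C1, is blocked and deactivated by the acyloxy group.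

Step 13
Reactants: 24 the enone
Product: 26 tert-butyl (1S,4R,7S,8aR)-4-{[(2E,4S)-2,4-dimethyloct-2-enoyl]oxy}-8a-methyl-6-oxo-7-(3-oxoprop-1-en-2-yl)-1,2,3,4,6,7,8,8a-octahydronaphthalene-1-carboxylate, via allylic alcohol 25 (not isolated)
Conditions: SeO2 (0.5 equiv), t-BuOOH, CH2Cl2, rt; Dess–Martin periodinane, NaHCO3, CH2Cl2, 0 °C → rt
Reagents that add atoms: tert-butyl hydroperoxide, CC(C)(C)OO; selenium dioxide (oxygen carrier), O=[Se]=O
Why: The selenium dioxide ene reaction/[2,3]-sigmatropic shift (Riley-type allylic oxidation) should attack the only electron-rich alkene left, the isopropenyl group, at its methyl group (C7–H is electron-poor, being α to the ketone), and the periodinane should take the allylic alcohol on to the enal under buffered, non-basic conditions that neither epimerise C7 nor move the double bond.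

Step 14
Reactants: 26 the tert-butyl ester
Product: 27 integric acid [(1S,4R,7S,8aR)-4-{[(2E,4S)-2,4-dimethyloct-2-enoyl]oxy}-8a-methyl-6-oxo-7-(3-oxoprop-1-en-2-yl)-1,2,3,4,6,7,8,8a-octahydronaphthalene-1-carboxylic acid]
Conditions: TFA, CH2Cl2, 0 °C
Reagents that add atoms: none
Why: Acidolysis of the tert-butyl ester (E1, loss of isobutene) should free the C15 acid without base, so that the enoate ester at C1, the enal and the epimerisable C7 centre are not touched.

**Compound list**

1 | (+)-β-pinene, (1R,5R)-6,6-dimethyl-2-methylidenebicyclo[3.1.1]heptane | C=C1CC[C@@H]2C[C@H]1C2(C)C | starting material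
2 | spiro ozonide (1,2,4-trioxolane) of 1, mixture at the spiro carbon | C1OC2(OO1)CC[C@@H]3C[C@H]2C3(C)C | intermediate (not isolated)
3 | (−)-nopinone, (1S,5R)-6,6-dimethylbicyclo[3.1.1]heptan-2-one | O=C1CC[C@@H]2C[C@H]1C2(C)C | intermediate
4 | tert-butyl glyoxylate | O=CC(=O)OC(C)(C)C | starting material
5 | lithium aldolate of 3 and 4 (C3–CH(OLi)CO2tBu, diastereomer mixture) | O=C1C(C(O[Li])C(=O)OC(C)(C)C)C[C@@H]2C[C@H]1C2(C)C | intermediate (not isolated)
6 | mesylate of the aldol adduct (diastereomer mixture) | O=C1C(C(OS(C)(=O)=O)C(=O)OC(C)(C)C)C[C@@H]2C[C@H]1C2(C)C | intermediate (not isolated)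
7 | tert-butyl (2E)-2-[(1S,5S)-6,6-dimethyl-2-oxobicyclo[3.1.1]heptan-3-ylidene]acetate | O=C1/C(=C/C(=O)OC(C)(C)C)C[C@@H]2C[C@H]1C2(C)C | intermediate
8 | but-3-enylmagnesium bromide | C=CCC[Mg]Br | starting material
9 | bromomagnesium enolate of the conjugate adduct (C10–O, C10=C5; C4 S) | Br[Mg]OC1=C([C@H](CCC=C)C(=O)OC(C)(C)C)C[C@@H]2C[C@H]1C2(C)C | intermediate (not isolated)
10 | tert-butyl (2S)-2-[(1S,3R,5S)-3,6,6-trimethyl-2-oxobicyclo[3.1.1]heptan-3-yl]hex-5-enoate | O=C1[C@@](C)([C@H](CCC=C)C(=O)OC(C)(C)C)C[C@@H]2C[C@H]1C2(C)C | intermediate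
11 | tert-butyl (2S)-2-[(1S,3R,5S)-3,6,6-trimethyl-2-methylidenebicyclo[3.1.1]heptan-3-yl]hex-5-enoate | C=C1[C@@](C)([C@H](CCC=C)C(=O)OC(C)(C)C)C[C@@H]2C[C@H]1C2(C)C | intermediate
12 | tert-butyl (1S,5S,7S,8aR)-8a,9,9-trimethyl-1,2,3,5,6,7,8,8a-octahydro-5,7-methanonaphthalene-1-carboxylate | CC(C)(C)OC(=O)[C@H]1CCC=C2[C@]1(C)C[C@@H]3C[C@H]2C3(C)C | intermediate
13 | tert-butyl (1S,4R,4aS,5S,7S,8aR)-4,4a-epoxy-8a,9,9-trimethyldecahydro-5,7-methanonaphthalene-1-carboxylate | CC(C)(C)OC(=O)[C@H]1CC[C@H]2O[C@@]23[C@]1(C)C[C@@H]4C[C@H]3C4(C)C | intermediate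
14 | tert-butyl (1S,4R,7S,8aR)-4-hydroxy-8a-methyl-7-(prop-1-en-2-yl)-1,2,3,4,6,7,8,8a-octahydronaphthalene-1-carboxylate | C=C(C)[C@@H]1C[C@@]2(C)C(=CC1)[C@H](O)CC[C@@H]2C(=O)OC(C)(C)C | intermediate
15 | (R)-3-bromo-2-methylpropan-1-ol | C[C@H](CO)CBr | starting material
16 | propylmagnesium bromide | CCC[Mg]Br | starting material
17 | (S)-2-methylhexan-1-ol | C[C@H](CO)CCCC | intermediate
18 | ethyl 2-(triphenylphosphoranylidene)propanoate | CCOC(=O)C(C)=P(c1ccccc1)(c1ccccc1)c1ccccc1 | starting material
19 | (S)-2-methylhexanal | C[C@H](C=O)CCCC | intermediate (not isolated)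
20 | ethyl (2E,4S)-2,4-dimethyloct-2-enoate | CCOC(=O)/C(C)=C/[C@@H](C)CCCC | intermediate
21 | (2E,4S)-2,4-dimethyloct-2-enoic acid | OC(=O)/C(C)=C/[C@@H](C)CCCC | intermediate
22 | (2E,4S)-2,4-dimethyloct-2-enoic 2,4,6-trichlorobenzoic anhydride | O=C(OC(=O)c1c(Cl)cc(Cl)cc1Cl)/C(C)=C/[C@@H](C)CCCC | intermediate (not isolated)
23 | tert-butyl (1S,4R,7S,8aR)-4-{[(2E,4S)-2,4-dimethyloct-2-enoyl]oxy}-8a-methyl-7-(prop-1-en-2-yl)-1,2,3,4,6,7,8,8a-octahydronaphthalene-1-carboxylate | C=C(C)[C@@H]1C[C@@]2(C)C(=CC1)[C@H](OC(=O)/C(C)=C/[C@@H](C)CCCC)CC[C@@H]2C(=O)OC(C)(C)C | intermediate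
24 | tert-butyl (1S,4R,7S,8aR)-4-{[(2E,4S)-2,4-dimethyloct-2-enoyl]oxy}-8a-methyl-6-oxo-7-(prop-1-en-2-yl)-1,2,3,4,6,7,8,8a-octahydronaphthalene-1-carboxylate | C=C(C)[C@@H]1C[C@@]2(C)C(=CC1=O)[C@H](OC(=O)/C(C)=C/[C@@H](C)CCCC)CC[C@@H]2C(=O)OC(C)(C)C | intermediate
25 | tert-butyl (1S,4R,7S,8aR)-4-{[(2E,4S)-2,4-dimethyloct-2-enoyl]oxy}-7-(3-hydroxyprop-1-en-2-yl)-8a-methyl-6-oxo-1,2,3,4,6,7,8,8a-octahydronaphthalene-1-carboxylate | C=C(CO)[C@@H]1C[C@@]2(C)C(=CC1=O)[C@H](OC(=O)/C(C)=C/[C@@H](C)CCCC)CC[C@@H]2C(=O)OC(C)(C)C | intermediate (not isolated)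
26 | tert-butyl (1S,4R,7S,8aR)-4-{[(2E,4S)-2,4-dimethyloct-2-enoyl]oxy}-8a-methyl-6-oxo-7-(3-oxoprop-1-en-2-yl)-1,2,3,4,6,7,8,8a-octahydronaphthalene-1-carboxylate | C=C(C=O)[C@@H]1C[C@@]2(C)C(=CC1=O)[C@H](OC(=O)/C(C)=C/[C@@H](C)CCCC)CC[C@@H]2C(=O)OC(C)(C)C | intermediate
27 | integric acid, (1S,4R,7S,8aR)-4-{[(2E,4S)-2,4-dimethyloct-2-enoyl]oxy}-8a-methyl-6-oxo-7-(3-oxoprop-1-en-2-yl)-1,2,3,4,6,7,8,8a-octahydronaphthalene-1-carboxylic acid | C=C(C=O)[C@@H]1C[C@@]2(C)C(=CC1=O)[C@H](OC(=O)/C(C)=C/[C@@H](C)CCCC)CC[C@@H]2C(=O)O | target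

**Step count and risks**

Total step count: 14. Longest linear sequence: 11 (steps 1–7 and 11–14); the side chain takes steps 8–10.

Steps most likely to fail:

Step 7. The C11 radical may be reduced (hydrogen abstraction from THF, or reduction and protonation) instead of being dehydrogenated, and the C10 radical may be intercepted before the ring opens. The fallback replaces the radical scission by the polar one with water capture; it sets out from 13 and returns at 23. Hydrolytic opening of 13 with a trace of perchloric acid in aqueous acetone at 0 °C should let the C10 cation fragment and water trap the C11 cation, giving the diol tert-butyl (1S,4R,7S,8aR)-4-hydroxy-7-(2-hydroxypropan-2-yl)-8a-methyl-1,2,3,4,6,7,8,8a-octahydronaphthalene-1-carboxylate F1. Its secondary allylic hydroxyl alone should then be esterified with 21 under the Yamaguchi conditions of step 11 to the hydroxy ester tert-butyl (1S,4R,7S,8aR)-4-{[(2E,4S)-2,4-dimethyloct-2-enoyl]oxy}-7-(2-hydroxypropan-2-yl)-8a-methyl-1,2,3,4,6,7,8,8a-octahydronaphthalene-1-carboxylate F2. Dehydration of the tertiary alcohol with the Burgess reagent should give the isopropenyl compound 23.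

Step 13. The ene reaction may engage the C7–H instead of the methyl group, conversion may stall, or the product may be over-oxidised. The fallback replaces the selenium ene reaction by an electrophilic ene chlorination followed by N-oxide oxidation; it sets out from 24 and returns at 26. Hypochlorous acid (Ca(OCl)2, CO2, CH2Cl2/H2O, 0 °C) should convert the isopropenyl group into the allylic chloride tert-butyl (1S,4R,7S,8aR)-7-(3-chloroprop-1-en-2-yl)-4-{[(2E,4S)-2,4-dimethyloct-2-enoyl]oxy}-8a-methyl-6-oxo-1,2,3,4,6,7,8,8a-octahydronaphthalene-1-carboxylate F3. N-Methylmorpholine N-oxide in acetonitrile (Ganem-type oxidation) should then take the chloride to the enal 26 under nearly neutral conditions.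

Step 3. The very electron-poor alkene may be reduced by electron transfer instead of alkylated, and the hindered magnesium enolate may alkylate slowly or on oxygen, with proton exchange eroding the regiocontrol. The fallback separates the two bond formations; it sets out from 7 and returns at 10. The copper-catalysed addition of 8 is run in the presence of chlorotrimethylsilane and the silyl enol ether tert-butyl (2S)-2-[(1S,5S)-6,6-dimethyl-2-(trimethylsilyloxy)bicyclo[3.1.1]hept-2-en-3-yl]hex-5-enoate F4 is isolated. Benzyltrimethylammonium fluoride in THF in the presence of iodomethane should then release the ammonium enolate regiospecifically and methylate it, again anti to the bridge, to give 10.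

**Further compounds**

F1 | step 7 | tert-butyl (1S,4R,7S,8aR)-4-hydroxy-7-(2-hydroxypropan-2-yl)-8a-methyl-1,2,3,4,6,7,8,8a-octahydronaphthalene-1-carboxylate | CC(C)(O)[C@@H]1C[C@@]2(C)C(=CC1)[C@H](O)CC[C@@H]2C(=O)OC(C)(C)C
F2 | step 7 | tert-butyl (1S,4R,7S,8aR)-4-{[(2E,4S)-2,4-dimethyloct-2-enoyl]oxy}-7-(2-hydroxypropan-2-yl)-8a-methyl-1,2,3,4,6,7,8,8a-octahydronaphthalene-1-carboxylate | CC(C)(O)[C@@H]1C[C@@]2(C)C(=CC1)[C@H](OC(=O)/C(C)=C/[C@@H](C)CCCC)CC[C@@H]2C(=O)OC(C)(C)C
F3 | step 13 | tert-butyl (1S,4R,7S,8aR)-7-(3-chloroprop-1-en-2-yl)-4-{[(2E,4S)-2,4-dimethyloct-2-enoyl]oxy}-8a-methyl-6-oxo-1,2,3,4,6,7,8,8a-octahydronaphthalene-1-carboxylate | C=C(CCl)[C@@H]1C[C@@]2(C)C(=CC1=O)[C@H](OC(=O)/C(C)=C/[C@@H](C)CCCC)CC[C@@H]2C(=O)OC(C)(C)C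
F4 | step 3 | tert-butyl (2S)-2-[(1S,5S)-6,6-dimethyl-2-(trimethylsilyloxy)bicyclo[3.1.1]hept-2-en-3-yl]hex-5-enoate | C[Si](C)(C)OC1=C([C@H](CCC=C)C(=O)OC(C)(C)C)C[C@@H]2C[C@H]1C2(C)C
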